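The runs were generated by integration with constants of no real substance; scatter was added.

**The task.** 4 questions are asked, and I expect one clock to carry the question on the ash run.

| setting | birch | larch | alder | cedar | ash |
|---|---|---|---|---|---|
| starting material | 0.400 M | 0.240 M | 0.400 M | 0.400 M | 0.400 M |
| coupling partner | 0.400 M | 0.240 M | 0.600 M | 0.400 M | 0.400 M |
| free catalyst | 0.00200 M | 0.00200 M | 0.00200 M | 0.00100 M | 3.10 × 10⁻⁴ M |
| time |  |  |  |  | 39 min |

- birch run (time / min: [starting material] / M): 6.5: 0.3118; 13: 0.2496; 20: 0.1961; 26: 0.1603; 32: 0.1327; 39: 0.1083
- larch run (time / min: [starting material] / M): 6.5: 0.1822; 13: 0.1406; 20: 0.1069; 26: 0.0848; 32: 0.0692; 39: 0.0528
- alder run (time / min: [starting material] / M): 6.5: 0.3017; 13: 0.2330; 20: 0.1766; 26: 0.1407; 32: 0.1143; 39: 0.0866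
- cedar run (time / min: [starting material] / M): 6.5: 0.3506; 13: 0.3121; 20: 0.2752; 26: 0.2472; 32: 0.2240; 39: 0.1992

(standard deviation of a reading: 0.001 M)

* the exponent of [coupling partner] in the starting rate at the charge of the birch run (at the point where two percent of the starting material have become target)
* the exponent of [free catalyst] in the starting rate at the charge of the birch run (at the point where two percent of the starting material have become target)
* the larch run starts with 0.160 M less of starting material and of coupling partner than the birch run, and with no target. Compared where both hold the same amount of starting material, once fifteen percent of what the larch run was charged with has turned into target, is the larch run faster, slower or alike (within a tenth)?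
* starting material in the ash run at 39 min, as a share of the starting material charged

- Overall: starting material + coupling partner -> target, with free catalyst as catalyst.
- Constant volume, constant temperature.
- A reading of a species includes what of it is bound.
- An order is taken over about fifteen percent of the charge, up and down.

**One moment.** The birch and cedar runs share their starting material and coupling partner, but the cedar run has half the free catalyst. If rate goes with catalyst, the cedar run needs twice the time to reach any fraction of its charge. At 13 min the cedar run holds 78.0%. At 6.5 min the birch run holds 77.9%.

**The drift.** One early moment proves little: the comparison may drift as target piles up. So I look late. At 39 min the cedar run holds 49.8%. At half that time, interpolated on a logarithm, the birch run holds 49.9%. I see no drift, so I take the exponent of free catalyst as 1.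

**The clock.** I carry one quantity. It reads 6.04 min for the ash run at 39 min. It is the catalyst clock: elapsed time multiplied by the free catalyst charged, divided by the free catalyst of the birch run. The field calls this variable time normalisation.

**Ash estimate.** A straight line from the start to the first birch reading gives 79.5%. But the birch readings bend, so a straight line is the wrong shape. An exponential through the same reading gives 79.3%. I commit to that, with a scatter of 0.250% of the charge from that one reading. One objection stays: the ash charge of free catalyst is less than the cedar charge, so the clock is extrapolated there.

**Coupling partner.** By 6.5 min the alder run has lost 24.6% of its charge and the birch run 22.1%. With the alder partner charge as the step, that gives an exponent of 0.267. But the step is wide, and a dependence that flattens reads lower across a wide step than at its foot. I hold this as a low figure.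

**Same excess.** This is a same-excess comparison. Where the larch and birch runs hold equal starting material, they also hold equal coupling partner, but the birch run has made 0.160 M more target. I read the larch run over its first interval and the birch run between 13 min and 20 min. These intervals are centred differently, so I divide each rate by the starting material present. The ratio reads 1.23, so the larch run reads faster than the birch run.

**The forecast.** The forecast gives 0.3 and 1 for the exponents, faster for the larch run and 79.3% for the ash run, which it calls “an extrapolation below the tested catalyst range”.

**The result.** The flask gives exponents of 0.35 for coupling partner and 1.0 for free catalyst. The larch run is faster, with a ratio of 1.3, and the ash run holds 79.4%.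

    free catalyst + starting material → loaded catalyst + by-product (41.94 /M/min)
    loaded catalyst + coupling partner → target + free catalyst (77.40 /M/min)
    free catalyst + by-product ⇌ catalyst-by-product complex, settled at all times (3.210 /M)
    2 coupling partner ⇌ idle reagent dimer, settled at all times (2.680 /M)

**Clock and dimer.** On the catalyst clock the ash run stands at 6.04 min, less than the 7.68 min at which the birch run has made a quarter of its charge. The cedar run makes that quarter at 15.3 min, which reads 7.66 min on the same clock. With coupling partner parked as idle reagent dimer, the ash run holds 79.4% of its starting material, and without that parking it holds 74.4%.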